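**Plan**

- Numbering (carotenoid): the alkynyl ring is ring A (C1–C6), the chain runs C7–C15, and primed numbers are used for the 7′,8′-dihydro half (ring B).
- Cuts: C11=C12 and C11′=C12′ (two Horner–Wadsworth–Emmons olefinations on the C10 dialdehyde), C6–C7 (Sonogashira), C6′–C7′ (B-alkyl Suzuki), and in each ring the two bonds at C5 (one-carbon ring expansion).
- Enabling feature: in ring A, C6 (the sp2 carbon bearing the alkyne) is a ketone carbon in disguise (enol triflate) lying between quaternary C1 and C5, whose only substituent is a methyl group. Ring A is therefore a 2,2-dimethylcyclopentanone (C6, C1, C2, C3, C4) into whose C4–C6 bond C5 is inserted as CH(CH3) from diazoethane.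
- Forward order: enone → conjugate boration → five-membered ketone 5 → ring expansion to six-membered ketone 9 → triflate 11. Triflate 11 is used twice (ring A by Sonogashira, ring B by hydroboration/Suzuki), each time with the C5 phosphonate 14 or its diene 16. Then ring B C15 + C10 → C25, + ring A C15 → C40, and desilylation.
- Stereochemistry: C3 and C3′ both come from one copper-catalysed enantioselective conjugate boration. 9E and 9′E come from commercial (E)-3-methylpent-2-en-4-yn-1-ol, 13E/15E/13′E from the dialdehyde, and 11E/11′E from the two olefinations. No thermal or iodine equilibration is used, so the 9E enyne geometry should be kept.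

Key step: step 5

Remark on the chemistry: ketone 9 is carried as a mixture of epimers at its methyl-bearing carbon, because that centre becomes sp2 in step 6. Diazoethane is handled only as a cold, dilute solution.

**Route**

Step 1
Reactants: 1 2,2-dimethylcyclopentan-1-one
Product: 2 5,5-dimethylcyclopent-2-en-1-one
Conditions: IBX (1.5 equiv), DMSO/fluorobenzene, 70 °C
Reagents that add atoms: none
Why: IBX-mediated α,β-dehydrogenation of a ketone (Nicolaou dehydrogenation) should give a single enone, because only one α-carbon of 1 bears hydrogen.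

Step 2
Reactants: 2 5,5-dimethylcyclopent-2-en-1-one
Product: 4 (4S)-4-hydroxy-2,2-dimethylcyclopentan-1-one, via boryl ketone 3 (not isolated)
Conditions: CuCl (3 mol%), NaOtBu (6 mol%), QuinoxP* (4 mol%, the enantiomer that delivers 4S), B2pin2, MeOH (2 equiv), THF, rt; then NaBO3·4H2O, THF/H2O, rt
Reagents that add atoms: bis(pinacolato)diboron, CC1(C)OB(OC1(C)C)B1OC(C)(C)C(C)(C)O1 (boron of 3 only); sodium perborate, [Na+].[Na+].O[B-]1(O)OO[B-](O)(O)OO1 (the hydroxyl oxygen of 4)
Why: Copper-catalysed enantioselective conjugate boration of a cyclic enone places boron on the β-carbon under control of the chiral bisphosphine, which sets the future C3 and C3′ centre, and perborate oxidation of the C–B bond proceeds with retention.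

Step 3
Reactants: 4 (4S)-4-hydroxy-2,2-dimethylcyclopentan-1-one
Product: 5 (4S)-4-(tert-butyldimethylsilyloxy)-2,2-dimethylcyclopentan-1-one
Conditions: TBSCl, imidazole, DMF, 0 °C → rt
Reagents that add atoms: tert-butyldimethylsilyl chloride, CC(C)(C)[Si](C)(C)Cl
Why: Standard silylation of a secondary alcohol masks the hydroxyl against O-alkylation by diazoethane, against β-elimination and against the triflating agent, without touching the stereocentre.

Step 4
Reactants: 6 N-ethyl-N-nitrosourea
Product: 7 diazoethane (dried toluene solution, not concentrated)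
Conditions: 40% aq KOH, toluene, 0 °C; organic layer dried over KOH pellets and used cold
Reagents that add atoms: none
Why: Base-induced fragmentation of an N-alkyl-N-nitrosourea is the standard preparation of a non-stabilised diazoalkane.

Step 5
Reactants: 5 (4S)-4-(tert-butyldimethylsilyloxy)-2,2-dimethylcyclopentan-1-one; 7 diazoethane
Product: 9 (4R)-4-(tert-butyldimethylsilyloxy)-2,2,6-trimethylcyclohexan-1-one (both C6 epimers), via diazonium alkoxide 8 (not isolated)
Conditions: Sc(OTf)3 (10 mol%), toluene, −78 → −40 °C, slow addition of 7 (1.5 equiv)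
Reagents that add atoms: none
Why: Sc(OTf)3 activates the carbonyl of 5, the nucleophilic carbon of diazoethane adds to give diazonium alkoxide 8, and a 1,2-shift of the ring CH2–C(O) bond to the diazonium carbon with loss of N2 inserts the CH(CH3) unit and re-forms the ketone. The closest known reaction type is the Lewis-acid-catalysed homologation of cycloalkanones with diazoalkanes (Tiffeneau–Demjanov-type ring expansion). The six-membered ring is not closed by a cyclisation but arises from the five-membered ring by this one-carbon insertion, the migrating CH2 carbon forming the new bond to the inserted carbon. No stereocentre of the target is created: the silyloxy-bearing carbon is remote from the reacting centre and is carried through unchanged (its descriptor changes from S to R only because the ring neighbours change), and the new methyl-bearing centre forms without control, which is harmless because it becomes sp2 in step 6. The selectivity needed is migration of the CH2 carbon and not of the quaternary CMe2 carbon, and the gem-dimethyl group should secure it, since in Lewis-acid-promoted diazoalkane insertions the less substituted, less hindered α-carbon is the one that aligns with the departing N2 and migrates. A second insertion should be suppressed because the carbonyl of 9 lies between a quaternary and a tertiary carbon and is far less accessible than that of 5.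

Step 6
Reactants: 9 (4R)-4-(tert-butyldimethylsilyloxy)-2,2,6-trimethylcyclohexan-1-one
Product: 11 (4R)-4-(tert-butyldimethylsilyloxy)-2,6,6-trimethylcyclohex-1-en-1-yl trifluoromethanesulfonate, via lithium enolate 10 (not isolated)
Conditions: LiN(iPr)2, THF, −78 → 0 °C; then PhNTf2, −78 °C → rt
Reagents that add atoms: lithium diisopropylamide, [Li+].CC(C)[N-]C(C)C (lithium of 10 only); N-phenylbis(trifluoromethanesulfonimide), O=S(=O)(N(c1ccccc1)S(=O)(=O)C(F)(F)F)C(F)(F)F
Why: Enolate O-triflation is regiospecific here because only the methyl-bearing α-carbon has a hydrogen, so a single tetrasubstituted enol triflate forms, the epimeric centre is erased, and the silyl ether, γ to the enolate, cannot eliminate.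

Step 7
Reactants: 12 (2E)-3-methylpent-2-en-4-yn-1-ol
Product: 14 diethyl [(2E)-3-methylpent-2-en-4-yn-1-yl]phosphonate, via allylic bromide 13 (not isolated)
Conditions: PBr3 (0.4 equiv), pyridine (cat.), Et2O, −10 °C; then P(OEt)3, 90 °C
Reagents that add atoms: phosphorus tribromide, BrP(Br)Br (bromine of 13 only); triethyl phosphite, CCOP(OCC)OCC
Why: Bromination of the primary allylic alcohol followed by a Michaelis–Arbuzov reaction, both by SN2 attack at the primary carbon, should keep the E-trisubstituted double bond.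

Step 8
Reactants: 11 (4R)-4-(tert-butyldimethylsilyloxy)-2,6,6-trimethylcyclohex-1-en-1-yl trifluoromethanesulfonate; 14 diethyl [(2E)-3-methylpent-2-en-4-yn-1-yl]phosphonate
Product: 15 diethyl {(2E)-5-[(4R)-4-(tert-butyldimethylsilyloxy)-2,6,6-trimethylcyclohex-1-en-1-yl]-3-methylpent-2-en-4-yn-1-yl}phosphonate
Conditions: Pd(PPh3)4 (5 mol%), CuI (10 mol%), iPr2NH, DMF, rt → 45 °C, degassed
Reagents that add atoms: none
Why: Sonogashira coupling of the hindered enol triflate with the terminal enyne forms C6–C7 and leaves the E double bond, the silyl ether and the phosphonate untouched.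

Step 9
Reactants: 14 diethyl [(2E)-3-methylpent-2-en-4-yn-1-yl]phosphonate
Product: 16 diethyl [(2E)-3-methylpenta-2,4-dien-1-yl]phosphonate
Conditions: H2 (1 atm), Pd/CaCO3 poisoned with Pb(OAc)2, quinoline, EtOAc/hexane, rt, stopped after 1 equiv H2
Reagents that add atoms: none
Why: Lindlar-type semi-hydrogenation of the terminal alkyne should stop at the vinyl group and leave the E-trisubstituted alkene unchanged.

Step 10
Reactants: 16 diethyl [(2E)-3-methylpenta-2,4-dien-1-yl]phosphonate; 11 (4R)-4-(tert-butyldimethylsilyloxy)-2,6,6-trimethylcyclohex-1-en-1-yl trifluoromethanesulfonate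
Product: 18 diethyl {(2E)-5-[(4R)-4-(tert-butyldimethylsilyloxy)-2,6,6-trimethylcyclohex-1-en-1-yl]-3-methylpent-2-en-1-yl}phosphonate, via alkylborane 17 (not isolated)
Conditions: 9-BBN (1.1 equiv), THF, 0 °C → rt; then 11, PdCl2(dppf) (5 mol%), AsPh3, aq Cs2CO3, DMF, 50 °C
Reagents that add atoms: 9-borabicyclo[3.3.1]nonane, B1C2CCCC1CCC2 (boron of 17 only)
Why: 9-BBN should hydroborate only the monosubstituted vinyl terminus of the diene (boron on the end carbon, giving a stable homoallylic borane), and B-alkyl Suzuki–Miyaura coupling with the enol triflate then forms the C6′–C7′ sp2–sp3 bond without creating a stereocentre.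

Step 11
Reactants: 18 diethyl {(2E)-5-[(4R)-4-(tert-butyldimethylsilyloxy)-2,6,6-trimethylcyclohex-1-en-1-yl]-3-methylpent-2-en-1-yl}phosphonate; 19 (2E,4E,6E)-2,7-dimethylocta-2,4,6-trienedial
Product: 21 (2E,4E,6E,8E,10E)-13-[(4R)-4-(tert-butyldimethylsilyloxy)-2,6,6-trimethylcyclohex-1-en-1-yl]-2,7,11-trimethyltrideca-2,4,6,8,10-pentaenal, via lithiated phosphonate 20 (not isolated)
Conditions: n-BuLi, THF/DMPU, −78 °C; then cannulated into 19 (3 equiv), THF, −78 °C → rt, dark
Reagents that add atoms: n-butyllithium, [Li]CCCC (lithium of 20 only)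
Why: Horner–Wadsworth–Emmons olefination of the allylic phosphonate carbanion with one aldehyde group of the dialdehyde (excess dialdehyde, inverse addition) should give the E-C11′=C12′ bond through the favoured anti adduct.

Step 12
Reactants: 15 diethyl {(2E)-5-[(4R)-4-(tert-butyldimethylsilyloxy)-2,6,6-trimethylcyclohex-1-en-1-yl]-3-methylpent-2-en-4-yn-1-yl}phosphonate; 21 (2E,4E,6E,8E,10E)-13-[(4R)-4-(tert-butyldimethylsilyloxy)-2,6,6-trimethylcyclohex-1-en-1-yl]-2,7,11-trimethyltrideca-2,4,6,8,10-pentaenal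
Product: 23 (all-E,3R,3′R)-3,3′-bis(tert-butyldimethylsilyloxy)-7,8-didehydro-7′,8′-dihydro-β,β-carotene, via lithiated phosphonate 22 (not isolated)
Conditions: n-BuLi, THF/DMPU, −78 °C; then 21, −78 °C → rt, dark, argon
Reagents that add atoms: n-butyllithium, [Li]CCCC (lithium of 22 only)
Why: A second Horner–Wadsworth–Emmons olefination, with the enyne-conjugated allylic phosphonate carbanion generated and consumed cold, should form the E-C11=C12 bond kinetically and so avoid any equilibration that could turn the 9E enyne double bond to 9Z.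

Step 13
Reactants: 23 (all-E,3R,3′R)-3,3′-bis(tert-butyldimethylsilyloxy)-7,8-didehydro-7′,8′-dihydro-β,β-carotene
Product: 24 (all-E,3R,3′R)-7,8-didehydro-7′,8′-dihydro-β,β-carotene-3,3′-diol (CNP0178054.1)
Conditions: TBAF, THF, 0 °C → rt, dark, argon
Reagents that add atoms: none
Why: Fluoride-mediated cleavage of both silyl ethers is mild enough for the polyenyne and does not touch the two carbinol centres.

**Compound list**

1 | 2,2-dimethylcyclopentan-1-one | CC1(C)CCCC1=O | starting material
2 | 5,5-dimethylcyclopent-2-en-1-one | O=C1C=CCC1(C)C | intermediate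
3 | (4S)-2,2-dimethyl-4-(4,4,5,5-tetramethyl-1,3,2-dioxaborolan-2-yl)cyclopentan-1-one | O=C1C(C)(C)C[C@H](B2OC(C)(C)C(C)(C)O2)C1 | intermediate
4 | (4S)-4-hydroxy-2,2-dimethylcyclopentan-1-one | O=C1C(C)(C)C[C@H](O)C1 | intermediate
5 | (4S)-4-(tert-butyldimethylsilyloxy)-2,2-dimethylcyclopentan-1-one | O=C1C(C)(C)C[C@H](O[Si](C)(C)C(C)(C)C)C1 | intermediate
6 | N-ethyl-N-nitrosourea | CCN(N=O)C(N)=O | starting material
7 | diazoethane | CC=[N+]=[N-] | intermediate
8 | 1-[4-(tert-butyldimethylsilyloxy)-2,2-dimethyl-1-oxidocyclopentyl]ethane-1-diazonium (scandium-bound zwitterion; silyloxy carbon as in 5, the two new centres unassigned) | CC([N+]#N)C1([O-])C[C@@H](O[Si](C)(C)C(C)(C)C)CC1(C)C | intermediate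
9 | (4R)-4-(tert-butyldimethylsilyloxy)-2,2,6-trimethylcyclohexan-1-one (mixture of C6 epimers) | CC1C(=O)C(C)(C)C[C@H](O[Si](C)(C)C(C)(C)C)C1 | intermediate
10 | lithium (4R)-4-(tert-butyldimethylsilyloxy)-2,6,6-trimethylcyclohex-1-en-1-olate | [Li+].CC1=C([O-])C(C)(C)C[C@H](O[Si](C)(C)C(C)(C)C)C1 | intermediate
11 | (4R)-4-(tert-butyldimethylsilyloxy)-2,6,6-trimethylcyclohex-1-en-1-yl trifluoromethanesulfonate | CC1=C(OS(=O)(=O)C(F)(F)F)C(C)(C)C[C@H](O[Si](C)(C)C(C)(C)C)C1 | intermediate
12 | (2E)-3-methylpent-2-en-4-yn-1-ol | C#C/C(C)=C/CO | starting material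
13 | (3E)-5-bromo-3-methylpent-3-en-1-yne | C#C/C(C)=C/CBr | intermediate
14 | diethyl [(2E)-3-methylpent-2-en-4-yn-1-yl]phosphonate | C#C/C(C)=C/CP(=O)(OCC)OCC | intermediate
15 | diethyl {(2E)-5-[(4R)-4-(tert-butyldimethylsilyloxy)-2,6,6-trimethylcyclohex-1-en-1-yl]-3-methylpent-2-en-4-yn-1-yl}phosphonate | CC1=C(C#C/C(C)=C/CP(=O)(OCC)OCC)C(C)(C)C[C@H](O[Si](C)(C)C(C)(C)C)C1 | intermediate
16 | diethyl [(2E)-3-methylpenta-2,4-dien-1-yl]phosphonate | C=C/C(C)=C/CP(=O)(OCC)OCC | intermediate
17 | diethyl [(2E)-5-(9-borabicyclo[3.3.1]nonan-9-yl)-3-methylpent-2-en-1-yl]phosphonate | B1(CC/C(C)=C/CP(=O)(OCC)OCC)C2CCCC1CCC2 | intermediate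
18 | diethyl {(2E)-5-[(4R)-4-(tert-butyldimethylsilyloxy)-2,6,6-trimethylcyclohex-1-en-1-yl]-3-methylpent-2-en-1-yl}phosphonate | CC1=C(CC/C(C)=C/CP(=O)(OCC)OCC)C(C)(C)C[C@H](O[Si](C)(C)C(C)(C)C)C1 | intermediate
19 | (2E,4E,6E)-2,7-dimethylocta-2,4,6-trienedial | O=C/C(C)=C/C=C/C=C(C)/C=O | starting material
20 | lithium salt of 18, deprotonated at the carbon next to phosphorus | [Li+].CC1=C(CC/C(C)=C/[CH-]P(=O)(OCC)OCC)C(C)(C)C[C@H](O[Si](C)(C)C(C)(C)C)C1 | intermediate
21 | (2E,4E,6E,8E,10E)-13-[(4R)-4-(tert-butyldimethylsilyloxy)-2,6,6-trimethylcyclohex-1-en-1-yl]-2,7,11-trimethyltrideca-2,4,6,8,10-pentaenal | CC1=C(CC/C(C)=C/C=C/C(C)=C/C=C/C=C(C)/C=O)C(C)(C)C[C@H](O[Si](C)(C)C(C)(C)C)C1 | intermediate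
22 | lithium salt of 15, deprotonated at the carbon next to phosphorus | [Li+].CC1=C(C#C/C(C)=C/[CH-]P(=O)(OCC)OCC)C(C)(C)C[C@H](O[Si](C)(C)C(C)(C)C)C1 | intermediate
23 | (all-E,3R,3′R)-3,3′-bis(tert-butyldimethylsilyloxy)-7,8-didehydro-7′,8′-dihydro-β,β-carotene | CC1=C(C#C/C(C)=C/C=C/C(C)=C/C=C/C=C(C)/C=C/C=C(\C)CCC2=C(C)C[C@@H](O[Si](C)(C)C(C)(C)C)CC2(C)C)C(C)(C)C[C@H](O[Si](C)(C)C(C)(C)C)C1 | intermediate
24 | (all-E,3R,3′R)-7,8-didehydro-7′,8′-dihydro-β,β-carotene-3,3′-diol | CC1=C(C#C/C(C)=C/C=C/C(C)=C/C=C/C=C(C)/C=C/C=C(\C)CCC2=C(C)C[C@@H](O)CC2(C)C)C(C)(C)C[C@H](O)C1 | target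

**Totals**

Total step count: 13. Longest linear sequence: 9 steps (steps 1, 2, 3, 5, 6, 10, 11, 12, 13).

**Steps most likely to fail, each with a fallback**

Step 5 (ring expansion). The addition of the secondary diazoalkane to a carbonyl flanked by a quaternary carbon may be slow, so that Lewis-acid decomposition of diazoethane outruns it. Migration of the quaternary carbon or loss of the β-silyloxy group by elimination may also compete. The fallback inserts the carbon without its methyl group and adds the methyl group afterwards. It sets out from 5: BF3·OEt2-promoted homologation with commercial trimethylsilyldiazomethane (CH2Cl2, −78 °C), where the bulky silyl group reinforces migration of the CH2 carbon, should give the α-silyl ketone (4S)-4-(tert-butyldimethylsilyloxy)-2,2-dimethyl-6-(trimethylsilyl)cyclohexan-1-one F1. Protodesilylation (K2CO3, MeOH) should give (4R)-4-(tert-butyldimethylsilyloxy)-2,2-dimethylcyclohexan-1-one F2. Deprotonation at its only enolisable carbon (LiN(iPr)2, THF, −78 °C) and methylation with MeI should then give 9, where the route is rejoined.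

Step 10 (hydroboration/B-alkyl Suzuki). Oxidative addition and transmetalation at the tetrasubstituted triflate next to the gem-dimethyl group may be too slow, so that protodeboronation or β-hydride elimination of the alkyl group takes over. Hydroboration of the diene may also be less clean than expected. The fallback builds the C6′–C7′ bond by an iron-catalysed Grignard coupling and the side chain by carbonyl chemistry. It sets out from 11:
- Fe(acac)3-catalysed coupling (THF/NMP, −20 °C) with the Grignard reagent from commercial 2-(2-bromoethyl)-2-methyl-1,3-dioxolane should give 2-{2-[(4R)-4-(tert-butyldimethylsilyloxy)-2,6,6-trimethylcyclohex-1-en-1-yl]ethyl}-2-methyl-1,3-dioxolane F3.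
- Mild hydrolysis (PPTS, wet acetone) should give 4-[(4R)-4-(tert-butyldimethylsilyloxy)-2,6,6-trimethylcyclohex-1-en-1-yl]butan-2-one F4.
- Olefination with triethyl phosphonoacetate (NaH, THF) should give, after removal of the minor Z isomer, ethyl (2E)-5-[(4R)-4-(tert-butyldimethylsilyloxy)-2,6,6-trimethylcyclohex-1-en-1-yl]-3-methylpent-2-enoate F5.
- Reduction with iBu2AlH (CH2Cl2, −78 °C) should give (2E)-5-[(4R)-4-(tert-butyldimethylsilyloxy)-2,6,6-trimethylcyclohex-1-en-1-yl]-3-methylpent-2-en-1-ol F6.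
- PBr3 should give (4R)-1-[(3E)-5-bromo-3-methylpent-3-en-1-yl]-4-(tert-butyldimethylsilyloxy)-2,6,6-trimethylcyclohex-1-ene F7, and heating with P(OEt)3 should give 18, where the route is rejoined.

Step 12 (final olefination). The carbanion of 15 is delocalised over C11, C9 and the alkyne, so rotation about C9–C10 may erode the 9E geometry, attack through C9 may compete, and E-selectivity at C11=C12 may be incomplete. The fallback reverses the polarity, so that the enyne geometry sits in an aldehyde and the carbanion in the C25 partner. It sets out from 11, 12 and 21: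
- Sonogashira coupling of 11 with 12 (Pd(PPh3)4, CuI, iPr2NH) should give (2E)-5-[(4R)-4-(tert-butyldimethylsilyloxy)-2,6,6-trimethylcyclohex-1-en-1-yl]-3-methylpent-2-en-4-yn-1-ol F8.
- MnO2 oxidation should give (2E)-5-[(4R)-4-(tert-butyldimethylsilyloxy)-2,6,6-trimethylcyclohex-1-en-1-yl]-3-methylpent-2-en-4-ynal F9.
- NaBH4 reduction of 21 should give (2E,4E,6E,8E,10E)-13-[(4R)-4-(tert-butyldimethylsilyloxy)-2,6,6-trimethylcyclohex-1-en-1-yl]-2,7,11-trimethyltrideca-2,4,6,8,10-pentaen-1-ol F10.
- PPh3·HBr in CH2Cl2 at 0 °C, a medium in which the secondary silyl ether is expected to persist, should give [(2E,4E,6E,8E,10E)-13-[(4R)-4-(tert-butyldimethylsilyloxy)-2,6,6-trimethylcyclohex-1-en-1-yl]-2,7,11-trimethyltrideca-2,4,6,8,10-pentaen-1-yl]triphenylphosphonium bromide F11.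
- Wittig reaction of the ylide of F11 (NaOMe, CH2Cl2/MeOH, 0 °C) with F9 should give 23, where the route is rejoined.

Further compounds
F1 | step 5 | (4S)-4-(tert-butyldimethylsilyloxy)-2,2-dimethyl-6-(trimethylsilyl)cyclohexan-1-one | C[Si](C)(C)C1C(=O)C(C)(C)C[C@H](O[Si](C)(C)C(C)(C)C)C1
F2 | step 5 | (4R)-4-(tert-butyldimethylsilyloxy)-2,2-dimethylcyclohexan-1-one | O=C1C(C)(C)C[C@H](O[Si](C)(C)C(C)(C)C)CC1
F3 | step 10 | 2-{2-[(4R)-4-(tert-butyldimethylsilyloxy)-2,6,6-trimethylcyclohex-1-en-1-yl]ethyl}-2-methyl-1,3-dioxolane | CC1=C(CCC2(C)OCCO2)C(C)(C)C[C@H](O[Si](C)(C)C(C)(C)C)C1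
F4 | step 10 | 4-[(4R)-4-(tert-butyldimethylsilyloxy)-2,6,6-trimethylcyclohex-1-en-1-yl]butan-2-one | CC1=C(CCC(C)=O)C(C)(C)C[C@H](O[Si](C)(C)C(C)(C)C)C1
F5 | step 10 | ethyl (2E)-5-[(4R)-4-(tert-butyldimethylsilyloxy)-2,6,6-trimethylcyclohex-1-en-1-yl]-3-methylpent-2-enoate | CC1=C(CC/C(C)=C/C(=O)OCC)C(C)(C)C[C@H](O[Si](C)(C)C(C)(C)C)C1
F6 | step 10 | (2E)-5-[(4R)-4-(tert-butyldimethylsilyloxy)-2,6,6-trimethylcyclohex-1-en-1-yl]-3-methylpent-2-en-1-ol | CC1=C(CC/C(C)=C/CO)C(C)(C)C[C@H](O[Si](C)(C)C(C)(C)C)C1
F7 | step 10 | (4R)-1-[(3E)-5-bromo-3-methylpent-3-en-1-yl]-4-(tert-butyldimethylsilyloxy)-2,6,6-trimethylcyclohex-1-ene | CC1=C(CC/C(C)=C/CBr)C(C)(C)C[C@H](O[Si](C)(C)C(C)(C)C)C1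
F8 | step 12 | (2E)-5-[(4R)-4-(tert-butyldimethylsilyloxy)-2,6,6-trimethylcyclohex-1-en-1-yl]-3-methylpent-2-en-4-yn-1-ol | CC1=C(C#C/C(C)=C/CO)C(C)(C)C[C@H](O[Si](C)(C)C(C)(C)C)C1
F9 | step 12 | (2E)-5-[(4R)-4-(tert-butyldimethylsilyloxy)-2,6,6-trimethylcyclohex-1-en-1-yl]-3-methylpent-2-en-4-ynal | CC1=C(C#C/C(C)=C/C=O)C(C)(C)C[C@H](O[Si](C)(C)C(C)(C)C)C1
F10 | step 12 | (2E,4E,6E,8E,10E)-13-[(4R)-4-(tert-butyldimethylsilyloxy)-2,6,6-trimethylcyclohex-1-en-1-yl]-2,7,11-trimethyltrideca-2,4,6,8,10-pentaen-1-ol | CC1=C(CC/C(C)=C/C=C/C(C)=C/C=C/C=C(C)/CO)C(C)(C)C[C@H](O[Si](C)(C)C(C)(C)C)C1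
F11 | step 12 | [(2E,4E,6E,8E,10E)-13-[(4R)-4-(tert-butyldimethylsilyloxy)-2,6,6-trimethylcyclohex-1-en-1-yl]-2,7,11-trimethyltrideca-2,4,6,8,10-pentaen-1-yl]triphenylphosphonium bromide | CC1=C(CC/C(C)=C/C=C/C(C)=C/C=C/C=C(C)/C[P+](c2ccccc2)(c2ccccc2)c2ccccc2)C(C)(C)C[C@H](O[Si](C)(C)C(C)(C)C)C1.[Br-]
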